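**Retrosynthetic overview**
1. The hemiketal is the closed form of a hydroxy E-enone. Cutting the bond between the enone β-carbon and the right-hand ring CH gives a ring carboxylic acid (radical precursor) and a terminal ynone, joined by a visible-light photoredox decarboxylative radical addition that also sets that ring stereocenter.
2. Left ynone: photoredox Giese addition of a (2-hydroxy-2,6,6-trimethylcyclohexyl)acetic acid to a silylated enynone linchpin. The acid comes from (−)-verbenone by conjugate methylation/alkylation, cyclobutane opening, methyl addition and hydrodealkenylation.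
3. Right acid: from (+)-verbenone by conjugate butenylation/hydroxymethylation, cyclobutane opening, Hock carbon-to-oxygen shift, cross-metathesis, 7-endo epoxide closure, methyl addition and oxidation.
4. Ring order: left cyclohexane, right cyclohexane (both unmasked from the pinane), right oxepanone, and last the left hemiketal oxepane, which closes on its own.

Assumption: both verbenone enantiomers are treated as purchasable chiral-pool ketones (each is also one allylic oxidation from the corresponding cheap α-pinene); carbinol epimers of 23/24 and methyl epimers of 12/13/26 are carried as mixtures because they converge later.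

**Route**

Step 1
Reactants: 1 (1S,5S)-(−)-verbenone
Product: 3 methyl 2-[(1S,3R,5R)-4,4,6,6-tetramethyl-2-oxobicyclo[3.1.1]heptan-3-yl]acetate, via magnesium enolate 2 (not isolated)
Conditions: MeMgBr (1.3 equiv), CuBr·SMe2 (5 mol %), THF, −20 °C; then DMPU, BrCH2CO2Me, −20 → 25 °C
Reagents that add atoms: methylmagnesium bromide, C[Mg]Br; methyl bromoacetate, COC(=O)CBr
Why: Copper-catalysed Grignard conjugate addition (Kharasch type) makes the ring gem-dimethyl carbon and a regiodefined enolate, whose alkylation on the face anti to the gem-dimethyl cyclobutane bridge sets the side-chain-bearing ring stereocenter from the bought bridgehead centers.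

Step 2
Reactants: 3 methyl 2-[(1S,3R,5R)-4,4,6,6-tetramethyl-2-oxobicyclo[3.1.1]heptan-3-yl]acetate
Product: 4 methyl 2-[(1R,3S)-3-(2-chloropropan-2-yl)-2,2-dimethyl-6-oxocyclohexyl]acetate
Conditions: HCl (g), ZnCl2 (10 mol %), CH2Cl2, 0 → 25 °C
Reagents that add atoms: hydrogen chloride, Cl
Why: Acid-triggered Grob-type fragmentation of the α-cyclobutyl ketone (carbonyl-assisted heterolysis of the strained bond to a tertiary cation captured by chloride) opens the pinane to the cyclohexanone without touching the stereocenters, the equatorial α-hydrogen being poorly aligned for enolisation.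

Step 3
Reactants: 4 methyl 2-[(1R,3S)-3-(2-chloropropan-2-yl)-2,2-dimethyl-6-oxocyclohexyl]acetate
Product: 5 methyl 2-[(1R,3S,6R)-3-(2-chloropropan-2-yl)-6-hydroxy-2,2,6-trimethylcyclohexyl]acetate
Conditions: MeMgBr (1.3 equiv), anhydrous CeCl3 (1.5 equiv), THF, −78 °C; aq. NH4Cl
Reagents that add atoms: methylmagnesium bromide, C[Mg]Br
Why: Cerium-mediated Grignard 1,2-addition to the ketone (ester untouched at −78 °C); the equatorial 2-chloropropan-2-yl group locks the chair with the acetate arm axial, the syn-axial methyl of the gem-dimethyl group blocks the opposite face, so methyl enters from the side-chain face and gives the (R)-carbinol with hydroxyl trans to the side chain.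

Step 4
Reactants: 5 methyl 2-[(1R,3S,6R)-3-(2-chloropropan-2-yl)-6-hydroxy-2,2,6-trimethylcyclohexyl]acetate
Product: 6 2-[(1R,3R,6R)-6-hydroxy-2,2,6-trimethyl-3-(prop-1-en-2-yl)cyclohexyl]acetic acid
Conditions: t-BuOK (4 equiv), DMSO, 25 °C; then H2O; aq. HCl work-up
Reagents that add atoms: water, O
Why: E2 dehydrochlorination with a bulky base gives the Hofmann (isopropenyl) alkene, and the hydroxide formed on adding water saponifies the methyl ester in the same pot.

Step 5
Reactants: 6 2-[(1R,3R,6R)-6-hydroxy-2,2,6-trimethyl-3-(prop-1-en-2-yl)cyclohexyl]acetic acid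
Product: 8 2-[(1R,2R)-2-hydroxy-2,6,6-trimethylcyclohexyl]acetic acid, via methoxy hydroperoxide 7 (not isolated)
Conditions: O3, MeOH/CH2Cl2, −78 °C; then FeSO4·7H2O (1.2 equiv), PhSH (1.5 equiv), −78 → 25 °C
Reagents that add atoms: none
Why: Ozonolysis in methanol, then divalent-iron reduction of the α-methoxy hydroperoxide, gives an alkoxy radical whose β-scission expels the ring radical, which thiophenol reduces (hydrodealkenylation); the three-carbon control element leaves a ring CH2 and no stereocenter is involved.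

Step 6
Reactants: 9 methacryloyl chloride; 10 bis(trimethylsilyl)acetylene
Product: 11 4-methyl-1-(trimethylsilyl)pent-4-en-1-yn-3-one
Conditions: AlCl3 (1.1 equiv), CH2Cl2, 0 °C
Reagents that add atoms: none
Why: Friedel–Crafts-type acylation of the silylalkyne (ipso substitution of one silyl group) gives the cross-conjugated enynone linchpin.

Step 7
Reactants: 8 2-[(1R,2R)-2-hydroxy-2,6,6-trimethylcyclohexyl]acetic acid; 11 4-methyl-1-(trimethylsilyl)pent-4-en-1-yn-3-one
Product: 13 6-[(1R,2R)-2-hydroxy-2,6,6-trimethylcyclohexyl]-4-methylhex-1-yn-3-one (C-4 epimers), via silyl ynone 12 (not isolated)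
Conditions: Ir[dF(CF3)ppy]2(dtbbpy)PF6 (1 mol %), K2HPO4 (1.2 equiv), DMF, 450 nm LEDs, 25 °C; then Na2B4O7·10H2O, MeOH/H2O, 25 °C
Reagents that add atoms: none
Why: Photoredox decarboxylative Giese addition: the primary ring-CH2 radical adds to the unhindered methacryloyl terminus rather than the silyl-shielded alkyne, and mild borax methanolysis frees the terminal ynone (the new methyl-bearing carbon forms as a mixture that is equilibrated in step 16).

Step 8
Reactants: 14 (1R,5R)-(+)-verbenone
Product: 17 [(1R,3R,4S,5S)-4-(but-3-en-1-yl)-4,6,6-trimethyl-2-oxobicyclo[3.1.1]heptan-3-yl]methyl acetate, via magnesium enolate 15 (not isolated), via magnesium aldolate 16 (not isolated)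
Conditions: CH2=CHCH2CH2MgBr (1.5 equiv), CuBr·SMe2 (10 mol %), THF, −30 °C; then CH2O (g), −40 °C; then Ac2O, −40 → 25 °C
Reagents that add atoms: but-3-enylmagnesium bromide, C=CCC[Mg]Br; formaldehyde, C=O; acetic anhydride, CC(=O)OC(C)=O
Why: Copper-catalysed conjugate addition and aldol trapping with formaldehyde both occur anti to the gem-dimethyl bridge, setting the quaternary methyl carbon and the adjacent CH from the bought bridgeheads; in-situ acetylation protects the aldol.

Step 9
Reactants: 17 [(1R,3R,4S,5S)-4-(but-3-en-1-yl)-4,6,6-trimethyl-2-oxobicyclo[3.1.1]heptan-3-yl]methyl acetate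
Product: 18 [(1R,2R,3R)-2-(but-3-en-1-yl)-3-(2-chloropropan-2-yl)-2-methyl-6-oxocyclohexyl]methyl acetate
Conditions: HCl (g), ZnCl2 (10 mol %), CH2Cl2, 0 → 25 °C
Reagents that add atoms: hydrogen chloride, Cl
Why: Same Grob-type cyclobutane fragmentation as in step 2; chloride captures the tertiary cation faster than it can reach the monosubstituted alkene, and the former bridgehead carbon keeps its configuration.

Step 10
Reactants: 18 [(1R,2R,3R)-2-(but-3-en-1-yl)-3-(2-chloropropan-2-yl)-2-methyl-6-oxocyclohexyl]methyl acetate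
Product: 20 [(1R,2R,3R)-2-(but-3-en-1-yl)-3-hydroxy-2-methyl-6-oxocyclohexyl]methyl acetate, via tertiary hydroperoxide 19 (not isolated)
Conditions: H2O2 (anhydrous, Et2O), AgOCOCF3 (1.1 equiv), −20 °C; then BF3·OEt2 (20 mol %), CH2Cl2, −20 → 0 °C; aq. NaHCO3
Reagents that add atoms: hydrogen peroxide, OO
Why: Silver-assisted perhydrolysis of the tertiary chloride and Hock (Criegee-type) rearrangement, in which the secondary ring carbon migrates from carbon to oxygen with retention and the 2-alkoxy-2-propyl cation is hydrolysed to acetone, turn the C–C bond of the bought bridgehead into the ring C–O bond with unchanged configuration.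

Step 11
Reactants: 20 [(1R,2R,3R)-2-(but-3-en-1-yl)-3-hydroxy-2-methyl-6-oxocyclohexyl]methyl acetate
Product: 21 [(1R,2R,3R)-3-hydroxy-2-methyl-2-(4-methylpent-3-en-1-yl)-6-oxocyclohexyl]methyl acetate
Conditions: 2-methylbut-2-ene (excess), (H2IMes)(PCy3)Cl2Ru=CHPh (second-generation Grubbs catalyst, 5 mol %), CH2Cl2, 40 °C
Reagents that add atoms: 2-methylbut-2-ene, CC=C(C)C
Why: Olefin cross-metathesis of the terminal alkene with 2-methylbut-2-ene installs the trisubstituted terminus; no stereocenter is affected.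

Step 12
Reactants: 21 [(1R,2R,3R)-3-hydroxy-2-methyl-2-(4-methylpent-3-en-1-yl)-6-oxocyclohexyl]methyl acetate
Product: 23 [(5aR,6R,9aR)-3-hydroxy-2,2,5a-trimethyl-7-oxodecahydro-1-benzoxepin-6-yl]methyl acetate (C-3 epimers), via epoxide 22 (not isolated)
Conditions: mCPBA (1.1 equiv), CH2Cl2, 0 °C; then TsOH·H2O (10 mol %), 0 → 25 °C
Reagents that add atoms: 3-chloroperbenzoic acid, OOC(=O)c1cccc(Cl)c1
Why: Prilezhaev epoxidation of the trisubstituted alkene and acid-catalysed 7-endo epoxide opening by the ring hydroxyl at the tertiary carbon close the trans-fused 2,2-dimethyloxepane; the new carbinol center is a mixture that is erased by oxidation in step 14.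

Step 13
Reactants: 23 [(5aR,6R,9aR)-3-hydroxy-2,2,5a-trimethyl-7-oxodecahydro-1-benzoxepin-6-yl]methyl acetate
Product: 24 (5aR,6R,7S,9aR)-6-(hydroxymethyl)-2,2,5a,7-tetramethyldecahydro-1-benzoxepine-3,7-diol (C-3 epimers)
Conditions: MeLi (6 equiv), THF, −78 → −40 °C; aq. NH4Cl
Reagents that add atoms: methyllithium, [Li]C
Why: Methyllithium cleaves the acetate and adds 1,2 to the ketone of the rigid trans-fused bicycle from the face of the axial alkoxymethyl group (alkoxide-directed), the other face being blocked by the syn-axial angular methyl, giving the (S)-carbinol with hydroxyl cis to the angular methyl.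

Step 14
Reactants: 24 (5aR,6R,7S,9aR)-6-(hydroxymethyl)-2,2,5a,7-tetramethyldecahydro-1-benzoxepine-3,7-diol
Product: 25 (5aR,6S,7S,9aR)-7-hydroxy-2,2,5a,7-tetramethyl-3-oxodecahydro-1-benzoxepine-6-carboxylic acid
Conditions: TEMPO (20 mol %), PhI(OAc)2 (5 equiv), MeCN/H2O 1:1, 25 °C
Reagents that add atoms: water, O
Why: Oxoammonium (TEMPO/PhI(OAc)2) oxidation takes the primary alcohol to the acid via the aldehyde hydrate and the secondary alcohol to the oxepanone, while tertiary alcohols are inert.

Step 15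
Reactants: 25 (5aR,6S,7S,9aR)-7-hydroxy-2,2,5a,7-tetramethyl-3-oxodecahydro-1-benzoxepine-6-carboxylic acid; 13 6-[(1R,2R)-2-hydroxy-2,6,6-trimethylcyclohexyl]-4-methylhex-1-yn-3-one
Product: 26 6-[(1R,2R)-2-hydroxy-2,6,6-trimethylcyclohexyl]-1-[(5aR,6S,7S,9aR)-7-hydroxy-2,2,5a,7-tetramethyl-3-oxodecahydro-1-benzoxepin-6-yl]-4-methylhex-1-en-3-one (E/Z and C-4 epimer mixture)
Conditions: Ir[dF(CF3)ppy]2(dtbbpy)PF6 (2 mol %), K2HPO4 (1.5 equiv), DMF, 450 nm LEDs, 25 °C
Reagents that add atoms: none
Why: Proposed new method: visible-light photoredox decarboxylative radical addition to a terminal ynone – the excited trivalent-iridium photocatalyst oxidises the hindered β-hydroxy carboxylate of 25, loss of CO2 gives the secondary ring radical flanked by two quaternary carbons, which attacks the terminal alkyne carbon of 13 from the face anti to the axial angular methyl and the axial tertiary hydroxyl (axial attack, so the new C–C bond lands cis to the oxepane CH2 as in the target), and the α-keto vinyl radical is reduced by divalent iridium and protonated to the enone; the closest known chemistry is the decarboxylative Giese addition of carboxylic acids to alkenyl Michael acceptors, which has not been shown for ynones with such β-hydroxy, doubly neopentylic radicals or used to set a ring stereocenter this way.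

Step 16
Reactants: 26 open-chain hydroxy enone (E/Z and C-4 epimer mixture)
Product: 27 CNP0307967.2, (2R,3R,5aR,9aR)-2-{(E)-2-[(5aR,6S,7S,9aR)-7-hydroxy-2,2,5a,7-tetramethyl-3-oxodecahydro-1-benzoxepin-6-yl]ethenyl}-3,6,6,9a-tetramethyldecahydro-1-benzoxepin-2-ol
Conditions: PhSH (10 mol %), DBU (30 mol %), CH2Cl2, 25 °C
Reagents that add atoms: none
Why: Thiolate Michael addition–elimination equilibrates the alkene to E, DBU epimerises the enolisable methyl-bearing carbon, and the tertiary hydroxyl closes onto the ketone to the seven-membered hemiketal, so the expected thermodynamic diastereomer (equatorial methyl, anomeric axial hydroxyl) is funnelled out under control of the fixed ring stereocenters.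

**Compound list**
1 | (1S,5S)-(−)-verbenone, (1S,5S)-4,6,6-trimethylbicyclo[3.1.1]hept-3-en-2-one | CC1=CC(=O)[C@H]2C[C@@H]1C2(C)C | starting material
2 | bromomagnesium enolate of (1S,5S)-4,4,6,6-tetramethylbicyclo[3.1.1]heptan-2-one (enolate double bond toward the gem-dimethyl carbon) | CC1(C)C=C(O[Mg]Br)[C@H]2C[C@@H]1C2(C)C | intermediate (not isolated)
3 | methyl 2-[(1S,3R,5R)-4,4,6,6-tetramethyl-2-oxobicyclo[3.1.1]heptan-3-yl]acetate (side chain anti to the cyclobutane gem-dimethyl bridge) | CC1(C)[C@@H](CC(=O)OC)C(=O)[C@H]2C[C@@H]1C2(C)C | intermediate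
4 | methyl 2-[(1R,3S)-3-(2-chloropropan-2-yl)-2,2-dimethyl-6-oxocyclohexyl]acetate | O=C1CC[C@H](C(C)(C)Cl)C(C)(C)[C@H]1CC(=O)OC | intermediate
5 | methyl 2-[(1R,3S,6R)-3-(2-chloropropan-2-yl)-6-hydroxy-2,2,6-trimethylcyclohexyl]acetate | C[C@@]1(O)CC[C@H](C(C)(C)Cl)C(C)(C)[C@H]1CC(=O)OC | intermediate
6 | 2-[(1R,3R,6R)-6-hydroxy-2,2,6-trimethyl-3-(prop-1-en-2-yl)cyclohexyl]acetic acid | C[C@@]1(O)CC[C@H](C(C)=C)C(C)(C)[C@H]1CC(=O)O | intermediate
7 | α-methoxy hydroperoxide from ozonolysis of 6 in methanol (1-hydroperoxy-1-methoxyethyl group in place of isopropenyl) | C[C@@]1(O)CC[C@H](C(C)(OC)OO)C(C)(C)[C@H]1CC(=O)O | intermediate (not isolated)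
8 | 2-[(1R,2R)-2-hydroxy-2,6,6-trimethylcyclohexyl]acetic acid | C[C@@]1(O)CCCC(C)(C)[C@H]1CC(=O)O | intermediate
9 | methacryloyl chloride | CC(=C)C(Cl)=O | starting material
10 | bis(trimethylsilyl)acetylene | C[Si](C)(C)C#C[Si](C)(C)C | starting material
11 | 4-methyl-1-(trimethylsilyl)pent-4-en-1-yn-3-one | CC(=C)C(=O)C#C[Si](C)(C)C | intermediate
12 | 6-[(1R,2R)-2-hydroxy-2,6,6-trimethylcyclohexyl]-4-methyl-1-(trimethylsilyl)hex-1-yn-3-one (C-4 epimers) | C[C@@]1(O)CCCC(C)(C)[C@H]1CCC(C)C(=O)C#C[Si](C)(C)C | intermediate (not isolated)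
13 | 6-[(1R,2R)-2-hydroxy-2,6,6-trimethylcyclohexyl]-4-methylhex-1-yn-3-one (C-4 epimers) | C[C@@]1(O)CCCC(C)(C)[C@H]1CCC(C)C(=O)C#C | intermediate
14 | (1R,5R)-(+)-verbenone, (1R,5R)-4,6,6-trimethylbicyclo[3.1.1]hept-3-en-2-one | CC1=CC(=O)[C@@H]2C[C@H]1C2(C)C | starting material
15 | bromomagnesium enolate of the 4-butenyl-4-methyl verbanone (butenyl anti to the bridge) | C[C@@]1(CCC=C)C=C(O[Mg]Br)[C@@H]2C[C@H]1C2(C)C | intermediate (not isolated)
16 | bromomagnesium aldolate (OMgBr form of the 3-hydroxymethyl ketone, CH2O group anti to the bridge) | C[C@@]1(CCC=C)[C@H](CO[Mg]Br)C(=O)[C@@H]2C[C@H]1C2(C)C | intermediate (not isolated)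
17 | [(1R,3R,4S,5S)-4-(but-3-en-1-yl)-4,6,6-trimethyl-2-oxobicyclo[3.1.1]heptan-3-yl]methyl acetate | C[C@@]1(CCC=C)[C@H](COC(C)=O)C(=O)[C@@H]2C[C@H]1C2(C)C | intermediate
18 | [(1R,2R,3R)-2-(but-3-en-1-yl)-3-(2-chloropropan-2-yl)-2-methyl-6-oxocyclohexyl]methyl acetate | O=C1CC[C@@H](C(C)(C)Cl)[C@](C)(CCC=C)[C@@H]1COC(C)=O | intermediate
19 | tertiary hydroperoxide (OOH in place of Cl of 18) | O=C1CC[C@@H](C(C)(C)OO)[C@](C)(CCC=C)[C@@H]1COC(C)=O | intermediate (not isolated)
20 | [(1R,2R,3R)-2-(but-3-en-1-yl)-3-hydroxy-2-methyl-6-oxocyclohexyl]methyl acetate | O=C1CC[C@@H](O)[C@](C)(CCC=C)[C@@H]1COC(C)=O | intermediate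
21 | [(1R,2R,3R)-3-hydroxy-2-methyl-2-(4-methylpent-3-en-1-yl)-6-oxocyclohexyl]methyl acetate | O=C1CC[C@@H](O)[C@](C)(CCC=C(C)C)[C@@H]1COC(C)=O | intermediate
22 | epoxide of 21 (2-(3,3-dimethyloxiran-2-yl)ethyl side chain, both epoxide epimers) | O=C1CC[C@@H](O)[C@](C)(CCC2OC2(C)C)[C@@H]1COC(C)=O | intermediate (not isolated)
23 | [(5aR,6R,9aR)-3-hydroxy-2,2,5a-trimethyl-7-oxodecahydro-1-benzoxepin-6-yl]methyl acetate (C-3 epimers, trans ring fusion) | O=C1CC[C@H]2OC(C)(C)C(O)CC[C@]2(C)[C@@H]1COC(C)=O | intermediate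
24 | (5aR,6R,7S,9aR)-6-(hydroxymethyl)-2,2,5a,7-tetramethyldecahydro-1-benzoxepine-3,7-diol (C-3 epimers) | C[C@]1(O)CC[C@H]2OC(C)(C)C(O)CC[C@]2(C)[C@@H]1CO | intermediate
25 | (5aR,6S,7S,9aR)-7-hydroxy-2,2,5a,7-tetramethyl-3-oxodecahydro-1-benzoxepine-6-carboxylic acid | C[C@]1(O)CC[C@H]2OC(C)(C)C(=O)CC[C@]2(C)[C@@H]1C(=O)O | intermediate
26 | 6-[(1R,2R)-2-hydroxy-2,6,6-trimethylcyclohexyl]-1-[(5aR,6S,7S,9aR)-7-hydroxy-2,2,5a,7-tetramethyl-3-oxodecahydro-1-benzoxepin-6-yl]-4-methylhex-1-en-3-one (E/Z and C-4 epimer mixture) | C[C@@]1(O)CCCC(C)(C)[C@H]1CCC(C)C(=O)C=C[C@H]1[C@@]2(C)CCC(=O)C(C)(C)O[C@@H]2CC[C@]1(C)O | intermediate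
27 | CNP0307967.2, (2R,3R,5aR,9aR)-2-{(E)-2-[(5aR,6S,7S,9aR)-7-hydroxy-2,2,5a,7-tetramethyl-3-oxodecahydro-1-benzoxepin-6-yl]ethenyl}-3,6,6,9a-tetramethyldecahydro-1-benzoxepin-2-ol | C[C@@H]1CC[C@@H]2C(C)(C)CCC[C@@]2(C)O[C@@]1(O)/C=C/[C@H]1[C@@]2(C)CCC(=O)C(C)(C)O[C@@H]2CC[C@]1(C)O | target

**Totals**
Total step count: 16. Longest linear sequence: 9 steps (14 → 27, steps 8–16).

**Three steps most likely to fail**

Step 15 (the proposed new step; risks are a slow or unselective radical addition, or ynone degradation). Fallback with known chemistry, setting out from 24 and 8 and coming back at 26: oxidise triol 24 with Dess–Martin periodinane (NaHCO3, CH2Cl2) to (5aR,6S,7S,9aR)-7-hydroxy-2,2,5a,7-tetramethyl-3-oxodecahydro-1-benzoxepine-6-carbaldehyde F1, whose ring CH center was already set anti to the pinane bridge in step 8. Run the known decarboxylative Giese addition of acid 8 to commercial 3-methylbut-3-en-2-one under the step-7 photoredox conditions to get 5-[(1R,2R)-2-hydroxy-2,6,6-trimethylcyclohexyl]-3-methylpentan-2-one F2. Form its kinetic methyl enolate with lithium diisopropylamide (LiN(iPr)2, 2.2 equiv, THF, −78 °C) and add F1 to give the aldol adduct F3. Dehydrate with MsCl/Et3N then DBU to the E-enone, which is 26, and continue with step 16.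

Step 10 (perhydrolysis/Hock rearrangement next to a ketone and an alkene). Fallback setting out from 18 and coming back at 24: eliminate HCl (LiBr, Li2CO3, DMF, 100 °C) to the isopropenyl ketone F4. Cross-metathesise its terminal alkene as in step 11 to the homoprenyl isopropenyl ketone F5 (the 1,1-disubstituted alkene is inert). Epoxidise the trisubstituted alkene selectively (mCPBA, 1.0 equiv, −20 °C) to epoxide F6. Ozonise the remaining isopropenyl group in MeOH/CH2Cl2 and treat with Ac2O, Et3N and DMAP (Criegee rearrangement, retention) to the ring acetate F7. Cleave both acetates with NH3/MeOH and cyclise with TsOH·H2O to the oxepane keto diol F8. Add MeLi as in step 13 to reach 24.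

Step 12 (6-exo tetrahydropyran formation may compete with the 7-endo closure). Fallback setting out from 21 and coming back at 23: intramolecular alkoxymercuration with Hg(OCOCF3)2 (CH2Cl2, −20 °C, then aq. KBr), which is Markovnikov by nature and puts oxygen on the tertiary carbon, gives the oxepanyl mercury bromide F9. Oxidative demercuration (NaBH4, O2, DMF) gives 23.

**Further compounds**
F1 | step 15 | (5aR,6S,7S,9aR)-7-hydroxy-2,2,5a,7-tetramethyl-3-oxodecahydro-1-benzoxepine-6-carbaldehyde | C[C@]1(O)CC[C@H]2OC(C)(C)C(=O)CC[C@]2(C)[C@@H]1C=O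
F2 | step 15 | 5-[(1R,2R)-2-hydroxy-2,6,6-trimethylcyclohexyl]-3-methylpentan-2-one (C-3 epimers) | C[C@@]1(O)CCCC(C)(C)[C@H]1CCC(C)C(C)=O
F3 | step 15 | aldol adduct of F2 and F1 (β-hydroxy ketone, carbinol epimers, ring configuration as in 26) | C[C@@]1(O)CCCC(C)(C)[C@H]1CCC(C)C(=O)CC(O)[C@H]1[C@@]2(C)CCC(=O)C(C)(C)O[C@@H]2CC[C@]1(C)O
F4 | step 10 | isopropenyl analogue of 18 (prop-1-en-2-yl in place of 2-chloropropan-2-yl, same configuration) | O=C1CC[C@@H](C(C)=C)[C@](C)(CCC=C)[C@@H]1COC(C)=O
F5 | step 10 | homoprenyl isopropenyl ketone (4-methylpent-3-en-1-yl in place of butenyl of F4) | O=C1CC[C@@H](C(C)=C)[C@](C)(CCC=C(C)C)[C@@H]1COC(C)=O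
F6 | step 10 | side-chain epoxide of F5 (both epoxide epimers) | O=C1CC[C@@H](C(C)=C)[C@](C)(CCC2OC2(C)C)[C@@H]1COC(C)=O
F7 | step 10 | ring acetate from Criegee rearrangement of F6 (acetoxy in place of isopropenyl, retention) | O=C1CC[C@@H](OC(C)=O)[C@](C)(CCC2OC2(C)C)[C@@H]1COC(C)=O
F8 | step 10 | (5aR,6R,9aR)-3-hydroxy-6-(hydroxymethyl)-2,2,5a-trimethyloctahydro-1-benzoxepin-7(2H)-one (C-3 epimers) | O=C1CC[C@H]2OC(C)(C)C(O)CC[C@]2(C)[C@@H]1CO
F9 | step 12 | bromomercurio analogue of 23 (HgBr in place of the oxepane hydroxyl, both epimers) | O=C1CC[C@H]2OC(C)(C)C([Hg]Br)CC[C@]2(C)[C@@H]1COC(C)=O
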